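**Retrosynthetic overview**
- The strategy rests on one feature of the oxepine ring O1–C2–C3–C4–C5=C6–C7: the saturated C4 is bonded to sp2 C5 of the cis-trisubstituted ring alkene. The ring is therefore opened at C4–C5 into a primary C4 radical (from the N-acyloxyphthalimide of the acid one carbon longer) and a (Z)-alkenyl iodide at C5.
- Target 39 ⇒ oxepine 25 by late operations: arm CH2CH2OTBS to aldehyde, aryllithium addition and oxidation to the aryl ketone, side-chain desilylation and coumaroylation, then removal of the silyl and MOM groups.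
- 25 ⇒ redox-active ester 24 ⇒ tertiary ether 19, made from hydroxy ester 10 and allylic bromide 18; the allyl group of 19 supplies C3, C4 and the carboxyl carbon that is lost.
- 10 comes from (R)-malic acid through its pivalaldehyde dioxolanone (self-regeneration of the C2 stereocentre, allylation with retention). 18 comes from 5-bromo-2-methylpent-2-ene (SeO2 sets the E side-chain alkene) and propargyl alcohol (copper-catalysed anti-carbomagnesiation/iodination sets the Z iodide).
- Only one ring is formed, the oxepine, in step 14; the two benzene rings are bought in.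

Key step: step 14

Remarks on the chemistry:
- Oxepine numbering O1, C2 (quaternary, R), C3, C4, C5=C6, C7 is used throughout.
- The carbinol centre made in step 18 is carried as a mixture of epimers because step 19 removes it.
- The hydroquinone is carried as its bis-MOM ether and the coumarate phenol as a TBS ether, so that no silyl group sits next to the aryllithium or the benzylic alkoxide in step 18.

**Step 1**
Reactants: 1 (R)-malic acid; 2 pivalaldehyde
Product: 3 2-[(2R,4R)-2-tert-butyl-5-oxo-1,3-dioxolan-4-yl]acetic acid (cis)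
Conditions: TsOH·H2O (cat.), H2SO4 (cat.), pentane, reflux, Dean–Stark; recrystallisation
Reagents that add atoms: none
Why: Acid-catalysed acetalisation of the α-hydroxy acid unit should give the five-membered cis-dioxolanone under thermodynamic control, storing the C2 configuration in the new acetal centre (self-regeneration of stereocentres).

**Step 2**
Reactants: 3 2-[(2R,4R)-2-tert-butyl-5-oxo-1,3-dioxolan-4-yl]acetic acid
Product: 4 (2R,5R)-2-tert-butyl-5-(2-hydroxyethyl)-1,3-dioxolan-4-one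
Conditions: BH3·THF, THF, 0 °C → rt; MeOH quench; used without storage
Reagents that add atoms: none
Why: Chemoselective borane reduction of the free carboxylic acid, which reacts much faster than the acylal-type lactone, at a stage where no alkene is present.

**Step 3**
Reactants: 4 (2R,5R)-2-tert-butyl-5-(2-hydroxyethyl)-1,3-dioxolan-4-one
Product: 5 (2R,5R)-2-tert-butyl-5-[2-(tert-butyldimethylsilyloxy)ethyl]-1,3-dioxolan-4-one
Conditions: TBSCl, imidazole, CH2Cl2, 0 °C → rt
Reagents that add atoms: tert-butyldimethylsilyl chloride, CC(C)(C)[Si](C)(C)Cl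
Why: Standard silylation of the primary alcohol, which also stops it from translactonising onto the dioxolanone.

**Step 4**
Reactants: 5 (2R,5R)-2-tert-butyl-5-[2-(tert-butyldimethylsilyloxy)ethyl]-1,3-dioxolan-4-one; 6 allyl bromide
Product: 8 (2R,5R)-5-allyl-2-tert-butyl-5-[2-(tert-butyldimethylsilyloxy)ethyl]-1,3-dioxolan-4-one, via lithium enolate 7 (not isolated)
Conditions: LiN(iPr)2, THF, −78 °C; allyl bromide, −78 → −30 °C
Reagents that add atoms: none
Why: Enolate alkylation of the dioxolanone, in which the tert-butyl group shields one face so that allyl bromide should enter trans to it, where the hydrogen stood, giving the quaternary centre with overall retention (R).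

**Step 5**
Reactants: 8 (2R,5R)-5-allyl-2-tert-butyl-5-[2-(tert-butyldimethylsilyloxy)ethyl]-1,3-dioxolan-4-one; 9 2-(trimethylsilyl)ethanol
Product: 10 2-(trimethylsilyl)ethyl (R)-2-[2-(tert-butyldimethylsilyloxy)ethyl]-2-hydroxypent-4-enoate
Conditions: Me3SiCH2CH2OH (excess), NaH (0.2 equiv), THF, 0 °C → rt
Reagents that add atoms: none
Why: Alkoxide-catalysed transesterification of the activated lactone carbonyl, after which the hemiacetal alkoxide sheds pivalaldehyde; the quaternary centre is not involved and keeps its configuration.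

**Step 6**
Reactants: 11 5-bromo-2-methylpent-2-ene
Product: 12 (E)-5-bromo-2-methylpent-2-en-1-ol
Conditions: SeO2 (0.5 equiv), t-BuOOH, salicylic acid (cat.), CH2Cl2, rt, stopped before over-oxidation
Reagents that add atoms: selenium dioxide, O=[Se]=O; tert-butyl hydroperoxide (terminal oxidant), CC(C)(C)OO
Why: Riley-type allylic oxidation (ene reaction, then 2,3-sigmatropic shift) should hydroxylate the methyl group trans to the chain and so give the E allylic alcohol.

**Step 7**
Reactants: 12 (E)-5-bromo-2-methylpent-2-en-1-ol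
Product: 13 {[(E)-5-bromo-2-methylpent-2-en-1-yl]oxy}(tert-butyl)diphenylsilane
Conditions: TBDPSCl, imidazole, CH2Cl2, rt
Reagents that add atoms: tert-butyldiphenylsilyl chloride, CC(C)(C)[Si](Cl)(c1ccccc1)c1ccccc1
Why: Standard silylation giving an ether that survives the Grignard, alkoxide, borane and electrochemical steps and can be told apart from the TBS ether later.

**Step 8**
Reactants: 13 {[(E)-5-bromo-2-methylpent-2-en-1-yl]oxy}(tert-butyl)diphenylsilane; 14 propargyl alcohol
Product: 17 (2Z,5E)-7-(tert-butyldiphenylsilyloxy)-2-(iodomethylidene)-6-methylhept-5-en-1-ol, via Grignard reagent 15 (not isolated), via alkenylmagnesium alkoxide 16 (not isolated)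
Conditions: Mg, THF, rt; added to 14 pre-treated with EtMgBr (1.0 equiv), CuI (10 mol %), Et2O–THF, rt; I2, −20 °C → rt
Reagents that add atoms: iodine, [I][I]
Why: Copper-catalysed anti-carbomagnesiation of the propargylic magnesium alkoxide should put the alkyl group on the internal carbon and magnesium on the terminal carbon cis to CH2O (five-membered chelate), and iodinolysis with retention gives the Z iodide.

**Step 9**
Reactants: 17 (2Z,5E)-7-(tert-butyldiphenylsilyloxy)-2-(iodomethylidene)-6-methylhept-5-en-1-ol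
Product: 18 {[(2E,6Z)-6-(bromomethyl)-7-iodo-2-methylhepta-2,6-dien-1-yl]oxy}(tert-butyl)diphenylsilane
Conditions: CBr4, PPh3, CH2Cl2, 0 °C
Reagents that add atoms: carbon tetrabromide, BrC(Br)(Br)Br
Why: Appel bromination of the primary allylic alcohol under neutral conditions that leave the alkenyl iodide geometry and the silyl ether alone.

**Step 10**
Reactants: 10 2-(trimethylsilyl)ethyl (R)-2-[2-(tert-butyldimethylsilyloxy)ethyl]-2-hydroxypent-4-enoate; 18 {[(2E,6Z)-6-(bromomethyl)-7-iodo-2-methylhepta-2,6-dien-1-yl]oxy}(tert-butyl)diphenylsilane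
Product: 19 2-(trimethylsilyl)ethyl (R)-2-{[(2Z,5E)-7-(tert-butyldiphenylsilyloxy)-2-(iodomethylidene)-6-methylhept-5-en-1-yl]oxy}-2-[2-(tert-butyldimethylsilyloxy)ethyl]pent-4-enoate
Conditions: NaH, Bu4NI (cat.), DMF–THF, 0 °C → rt
Reagents that add atoms: none
Why: Williamson etherification of the ester-stabilised tertiary alkoxide with a reactive primary allylic bromide; the centre has no hydrogen to lose, no β-carbonyl for retro-aldol cleavage, and the alkenyl iodide cannot eliminate.

**Step 11**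
Reactants: 19 2-(trimethylsilyl)ethyl (R)-2-{[(2Z,5E)-7-(tert-butyldiphenylsilyloxy)-2-(iodomethylidene)-6-methylhept-5-en-1-yl]oxy}-2-[2-(tert-butyldimethylsilyloxy)ethyl]pent-4-enoate
Product: 21 2-(trimethylsilyl)ethyl (R)-2-{[(2Z,5E)-7-(tert-butyldiphenylsilyloxy)-2-(iodomethylidene)-6-methylhept-5-en-1-yl]oxy}-2-[2-(tert-butyldimethylsilyloxy)ethyl]-5-hydroxypentanoate, via B-alkyl-9-BBN adduct 20 (not isolated)
Conditions: 9-BBN, THF, 0 °C → rt; NaBO3·4H2O, H2O, rt
Reagents that add atoms: sodium perborate (oxygen of the new hydroxyl), [Na+].[O-]OB=O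
Why: Anti-Markovnikov hydroboration–oxidation, in which 9-BBN should take the monosubstituted terminal alkene far faster than the two trisubstituted alkenes and perborate spares the ester and the alkenyl iodide.

**Step 12**
Reactants: 21 2-(trimethylsilyl)ethyl (R)-2-{[(2Z,5E)-7-(tert-butyldiphenylsilyloxy)-2-(iodomethylidene)-6-methylhept-5-en-1-yl]oxy}-2-[2-(tert-butyldimethylsilyloxy)ethyl]-5-hydroxypentanoate
Product: 22 (R)-4-{[(2Z,5E)-7-(tert-butyldiphenylsilyloxy)-2-(iodomethylidene)-6-methylhept-5-en-1-yl]oxy}-4-[2-(tert-butyldimethylsilyloxy)ethyl]-5-oxo-5-[2-(trimethylsilyl)ethoxy]pentanoic acid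
Conditions: TEMPO (cat.), PhI(OAc)2, MeCN–H2O (pH 7 buffer), rt
Reagents that add atoms: water, O
Why: Oxoammonium-mediated oxidation of the primary alcohol through the aldehyde hydrate to the acid, under near-neutral conditions that tolerate silyl ethers, alkenes and the alkenyl iodide.

**Step 13**
Reactants: 22 (R)-4-{[(2Z,5E)-7-(tert-butyldiphenylsilyloxy)-2-(iodomethylidene)-6-methylhept-5-en-1-yl]oxy}-4-[2-(tert-butyldimethylsilyloxy)ethyl]-5-oxo-5-[2-(trimethylsilyl)ethoxy]pentanoic acid; 23 N-hydroxyphthalimide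
Product: 24 1,3-dioxoisoindolin-2-yl ester of 22 (N-acyloxyphthalimide; R)
Conditions: iPrN=C=NiPr (DIC), DMAP (cat.), CH2Cl2, rt
Reagents that add atoms: none
Why: Steglich-type carbodiimide esterification of an unhindered primary-chain acid gives the redox-active ester.

**Step 14**
Reactants: 24 1,3-dioxoisoindolin-2-yl ester of 22
Product: 25 2-(trimethylsilyl)ethyl (R)-2-[2-(tert-butyldimethylsilyloxy)ethyl]-6-[(E)-5-(tert-butyldiphenylsilyloxy)-4-methylpent-3-en-1-yl]-2,3,4,7-tetrahydrooxepine-2-carboxylate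
Conditions: NiCl2·6H2O (20 mol %), 2,2'-bipyridine (20 mol %), AgNO3 (30 mol %), LiCl, DMF, Mg anode/reticulated vitreous carbon cathode, constant current (about 2.5 F/mol), 24 added by syringe pump to about 5 mM, rt, argon
Reagents that add atoms: none
Why: Proposed new method: cathodically formed low-valent bipyridine-nickel (zerovalent or monovalent) should add oxidatively to the C5–I bond with retention of the Z geometry, while one-electron reduction of the N-acyloxyphthalimide releases phthalimide anion and CO2 and leaves the primary C4 radical; capture of this radical by the tethered alkenylnickel and reductive elimination from the resulting trivalent nickel centre form C4–C5. The closest known reaction type is the intermolecular nickel-electrocatalytic decarboxylative alkenylation of N-hydroxyphthalimide esters with alkenyl halides, which has not been used to close a ring of this size. The oxepine O1–C2–C3–C4–C5=C6–C7 closes in a formal 7-endo sense (C4 onto the distal alkene carbon C5) through an eight-membered nickelacycle, and a free-radical ipso attack at C5 with loss of an iodine atom would give the same ring. No stereocentre is formed, the quaternary C2 is not touched, and the ring alkene is cis because iodine sits cis to C7 in 24. The step needs ring closure to outrun reduction, dimerisation and 1,5-hydrogen transfer from C7 of the C4 radical, which slow addition at high dilution and the proximity enforced by the Z geometry and the fully substituted C2 should secure, and it needs C5 over C6 regioselectivity, which follows from nickel sitting on C5 and from C6 being fully substituted.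

**Step 15**
Reactants: 25 2-(trimethylsilyl)ethyl (R)-2-[2-(tert-butyldimethylsilyloxy)ethyl]-6-[(E)-5-(tert-butyldiphenylsilyloxy)-4-methylpent-3-en-1-yl]-2,3,4,7-tetrahydrooxepine-2-carboxylate
Product: 26 2-(trimethylsilyl)ethyl (R)-6-[(E)-5-(tert-butyldiphenylsilyloxy)-4-methylpent-3-en-1-yl]-2-(2-hydroxyethyl)-2,3,4,7-tetrahydrooxepine-2-carboxylate
Conditions: HF·pyridine, pyridine, THF, 0 °C; used without storage
Reagents that add atoms: none
Why: Selective desilylation of the primary TBS ether in the presence of the bulkier TBDPS ether, in a buffered, non-basic medium that should hold back lactonisation onto the hindered ester.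

**Step 16**
Reactants: 26 2-(trimethylsilyl)ethyl (R)-6-[(E)-5-(tert-butyldiphenylsilyloxy)-4-methylpent-3-en-1-yl]-2-(2-hydroxyethyl)-2,3,4,7-tetrahydrooxepine-2-carboxylate
Product: 27 2-(trimethylsilyl)ethyl (R)-6-[(E)-5-(tert-butyldiphenylsilyloxy)-4-methylpent-3-en-1-yl]-2-(2-oxoethyl)-2,3,4,7-tetrahydrooxepine-2-carboxylate
Conditions: Dess–Martin periodinane, NaHCO3, CH2Cl2, 0 °C → rt
Reagents that add atoms: none
Why: Dess–Martin oxidation under buffered conditions gives the β-alkoxy aldehyde without base that could trigger β-elimination of the ring oxygen.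

**Step 17**
Reactants: 28 hydroquinone
Product: 29 1,4-bis(methoxymethoxy)benzene
Conditions: NaH, MOMCl, DMF, 0 °C → rt
Reagents that add atoms: chloromethyl methyl ether, COCCl
Why: Williamson-type acetal formation on both phenols gives a protected arene whose MOM groups direct ortho-lithiation and cannot migrate.

**Step 18**
Reactants: 27 2-(trimethylsilyl)ethyl (R)-6-[(E)-5-(tert-butyldiphenylsilyloxy)-4-methylpent-3-en-1-yl]-2-(2-oxoethyl)-2,3,4,7-tetrahydrooxepine-2-carboxylate; 29 1,4-bis(methoxymethoxy)benzene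
Product: 31 2-(trimethylsilyl)ethyl (R)-2-{2-[2,5-bis(methoxymethoxy)phenyl]-2-hydroxyethyl}-6-[(E)-5-(tert-butyldiphenylsilyloxy)-4-methylpent-3-en-1-yl]-2,3,4,7-tetrahydrooxepine-2-carboxylate (epimers at the carbinol carbon), via 2,5-bis(methoxymethoxy)phenyllithium 30 (not isolated)
Conditions: n-BuLi, THF, 0 °C (29 → 30); −78 °C, 27 in THF; AcOH, −78 °C
Reagents that add atoms: none
Why: MOM-directed ortho-lithiation followed by 1,2-addition to the aldehyde, which is far more electrophilic than the hindered ester; the new carbinol centre forms without control and is removed in step 19, and the cold acidic quench should keep the alkoxide from closing onto the ester.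

**Step 19**
Reactants: 31 2-(trimethylsilyl)ethyl (R)-2-{2-[2,5-bis(methoxymethoxy)phenyl]-2-hydroxyethyl}-6-[(E)-5-(tert-butyldiphenylsilyloxy)-4-methylpent-3-en-1-yl]-2,3,4,7-tetrahydrooxepine-2-carboxylate
Product: 32 2-(trimethylsilyl)ethyl (R)-2-{2-[2,5-bis(methoxymethoxy)phenyl]-2-oxoethyl}-6-[(E)-5-(tert-butyldiphenylsilyloxy)-4-methylpent-3-en-1-yl]-2,3,4,7-tetrahydrooxepine-2-carboxylate
Conditions: Dess–Martin periodinane, NaHCO3, CH2Cl2, rt
Reagents that add atoms: none
Why: Dess–Martin oxidation of the benzylic alcohol to the aryl ketone under buffered, non-basic conditions.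

**Step 20**
Reactants: 32 2-(trimethylsilyl)ethyl (R)-2-{2-[2,5-bis(methoxymethoxy)phenyl]-2-oxoethyl}-6-[(E)-5-(tert-butyldiphenylsilyloxy)-4-methylpent-3-en-1-yl]-2,3,4,7-tetrahydrooxepine-2-carboxylate
Product: 33 2-(trimethylsilyl)ethyl (R)-2-{2-[2,5-bis(methoxymethoxy)phenyl]-2-oxoethyl}-6-[(E)-5-hydroxy-4-methylpent-3-en-1-yl]-2,3,4,7-tetrahydrooxepine-2-carboxylate
Conditions: HF·pyridine, pyridine, THF, rt
Reagents that add atoms: none
Why: Fluoride-mediated cleavage of the primary allylic TBDPS ether in a buffered acidic medium that leaves the silylethyl ester, the MOM ethers and the β-alkoxy ketone intact.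

**Step 21**
Reactants: 34 p-coumaric acid
Product: 36 (E)-3-[4-(tert-butyldimethylsilyloxy)phenyl]prop-2-enoic acid, via bis-silylated coumarate 35 (not isolated)
Conditions: TBSCl (2.5 equiv), imidazole, DMF, rt; AcOH–THF–H2O, rt
Reagents that add atoms: tert-butyldimethylsilyl chloride, CC(C)(C)[Si](C)(C)Cl
Why: Exhaustive silylation followed by selective hydrolysis of the much more labile silyl ester leaves the aryl silyl ether and the E alkene of the acid.

**Step 22**
Reactants: 33 2-(trimethylsilyl)ethyl (R)-2-{2-[2,5-bis(methoxymethoxy)phenyl]-2-oxoethyl}-6-[(E)-5-hydroxy-4-methylpent-3-en-1-yl]-2,3,4,7-tetrahydrooxepine-2-carboxylate; 36 (E)-3-[4-(tert-butyldimethylsilyloxy)phenyl]prop-2-enoic acid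
Product: 37 2-(trimethylsilyl)ethyl (R)-2-{2-[2,5-bis(methoxymethoxy)phenyl]-2-oxoethyl}-6-[(E)-5-({(E)-3-[4-(tert-butyldimethylsilyloxy)phenyl]prop-2-enoyl}oxy)-4-methylpent-3-en-1-yl]-2,3,4,7-tetrahydrooxepine-2-carboxylate
Conditions: DIC, DMAP (cat.), CH2Cl2, 0 °C → rt
Reagents that add atoms: none
Why: Steglich esterification of the primary allylic alcohol by acyl transfer at oxygen, so neither alkene geometry is affected.

**Step 23**
Reactants: 37 2-(trimethylsilyl)ethyl (R)-2-{2-[2,5-bis(methoxymethoxy)phenyl]-2-oxoethyl}-6-[(E)-5-({(E)-3-[4-(tert-butyldimethylsilyloxy)phenyl]prop-2-enoyl}oxy)-4-methylpent-3-en-1-yl]-2,3,4,7-tetrahydrooxepine-2-carboxylate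
Product: 38 (R)-2-{2-[2,5-bis(methoxymethoxy)phenyl]-2-oxoethyl}-6-[(E)-5-{[(E)-3-(4-hydroxyphenyl)prop-2-enoyl]oxy}-4-methylpent-3-en-1-yl]-2,3,4,7-tetrahydrooxepine-2-carboxylic acid
Conditions: TASF [(Me2N)3S+ Me3SiF2−], DMF, 0 °C → rt; cold dilute HCl work-up
Reagents that add atoms: none
Why: Fluoride-mediated desilylation, in which attack at silicon fragments the β-silylethyl ester to carboxylate, ethene and Me3SiF and cleaves the aryl silyl ether, with an anhydrous, weakly basic fluoride source chosen to spare the cinnamate ester and the β-alkoxy ketone.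

**Step 24**
Reactants: 38 (R)-2-{2-[2,5-bis(methoxymethoxy)phenyl]-2-oxoethyl}-6-[(E)-5-{[(E)-3-(4-hydroxyphenyl)prop-2-enoyl]oxy}-4-methylpent-3-en-1-yl]-2,3,4,7-tetrahydrooxepine-2-carboxylic acid
Product: 39 (R)-2-[2-(2,5-dihydroxyphenyl)-2-oxoethyl]-6-[(E)-5-{[(E)-3-(4-hydroxyphenyl)prop-2-enoyl]oxy}-4-methylpent-3-en-1-yl]-2,3,4,7-tetrahydrooxepine-2-carboxylic acid (CNP0602535.1)
Conditions: HCl (2 M aq), THF, 40 °C, argon
Reagents that add atoms: none
Why: Acid-catalysed acetal hydrolysis of the two aryl MOM ethers (the one ortho to the ketone is assisted by the carbonyl) in a methanol-free medium, so that the free acid is not esterified and the allylic ester, ring ether and alkenes should survive.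

**Compound list**
1 | (R)-malic acid | O[C@H](CC(=O)O)C(=O)O | starting material
2 | pivalaldehyde | CC(C)(C)C=O | starting material
3 | 2-[(2R,4R)-2-tert-butyl-5-oxo-1,3-dioxolan-4-yl]acetic acid | CC(C)(C)[C@@H]1O[C@H](CC(=O)O)C(=O)O1 | intermediate
4 | (2R,5R)-2-tert-butyl-5-(2-hydroxyethyl)-1,3-dioxolan-4-one | CC(C)(C)[C@@H]1O[C@H](CCO)C(=O)O1 | intermediate
5 | (2R,5R)-2-tert-butyl-5-[2-(tert-butyldimethylsilyloxy)ethyl]-1,3-dioxolan-4-one | CC(C)(C)[C@@H]1O[C@H](CCO[Si](C)(C)C(C)(C)C)C(=O)O1 | intermediate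
6 | allyl bromide | C=CCBr | starting material
7 | lithium enolate of 5 (acetal centre R) | CC(C)(C)[C@@H]1OC(CCO[Si](C)(C)C(C)(C)C)=C([O-])O1.[Li+] | intermediate
8 | (2R,5R)-5-allyl-2-tert-butyl-5-[2-(tert-butyldimethylsilyloxy)ethyl]-1,3-dioxolan-4-one | CC(C)(C)[C@@H]1O[C@@](CCO[Si](C)(C)C(C)(C)C)(CC=C)C(=O)O1 | intermediate
9 | 2-(trimethylsilyl)ethanol | C[Si](C)(C)CCO | starting material
10 | 2-(trimethylsilyl)ethyl (R)-2-[2-(tert-butyldimethylsilyloxy)ethyl]-2-hydroxypent-4-enoate | O[C@@](CCO[Si](C)(C)C(C)(C)C)(CC=C)C(=O)OCC[Si](C)(C)C | intermediate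
11 | 5-bromo-2-methylpent-2-ene | CC(C)=CCCBr | starting material
12 | (E)-5-bromo-2-methylpent-2-en-1-ol | C/C(=C\CCBr)CO | intermediate
13 | {[(E)-5-bromo-2-methylpent-2-en-1-yl]oxy}(tert-butyl)diphenylsilane | C/C(=C\CCBr)CO[Si](c1ccccc1)(c1ccccc1)C(C)(C)C | intermediate
14 | propargyl alcohol | C#CCO | starting material
15 | {(E)-5-(tert-butyldiphenylsilyloxy)-4-methylpent-3-en-1-yl}magnesium bromide | C/C(=C\CC[Mg]Br)CO[Si](c1ccccc1)(c1ccccc1)C(C)(C)C | intermediate
16 | bromomagnesium (2Z,5E)-2-[(bromomagnesio)methylidene]-7-(tert-butyldiphenylsilyloxy)-6-methylhept-5-en-1-olate | C/C(=C\CC/C(=C/[Mg]Br)CO[Mg]Br)CO[Si](c1ccccc1)(c1ccccc1)C(C)(C)C | intermediate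
17 | (2Z,5E)-7-(tert-butyldiphenylsilyloxy)-2-(iodomethylidene)-6-methylhept-5-en-1-ol | C/C(=C\CC/C(=C/I)CO)CO[Si](c1ccccc1)(c1ccccc1)C(C)(C)C | intermediate
18 | {[(2E,6Z)-6-(bromomethyl)-7-iodo-2-methylhepta-2,6-dien-1-yl]oxy}(tert-butyl)diphenylsilane | C/C(=C\CC/C(=C/I)CBr)CO[Si](c1ccccc1)(c1ccccc1)C(C)(C)C | intermediate
19 | 2-(trimethylsilyl)ethyl (R)-2-{[(2Z,5E)-7-(tert-butyldiphenylsilyloxy)-2-(iodomethylidene)-6-methylhept-5-en-1-yl]oxy}-2-[2-(tert-butyldimethylsilyloxy)ethyl]pent-4-enoate | C/C(=C\CC/C(=C/I)CO[C@@](CCO[Si](C)(C)C(C)(C)C)(CC=C)C(=O)OCC[Si](C)(C)C)CO[Si](c1ccccc1)(c1ccccc1)C(C)(C)C | intermediate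
20 | B-alkyl-9-BBN adduct of 19 (boron on the terminal carbon of the former allyl group; R) | C/C(=C\CC/C(=C/I)CO[C@@](CCO[Si](C)(C)C(C)(C)C)(CCCB1C2CCCC1CCC2)C(=O)OCC[Si](C)(C)C)CO[Si](c1ccccc1)(c1ccccc1)C(C)(C)C | intermediate
21 | 2-(trimethylsilyl)ethyl (R)-2-{[(2Z,5E)-7-(tert-butyldiphenylsilyloxy)-2-(iodomethylidene)-6-methylhept-5-en-1-yl]oxy}-2-[2-(tert-butyldimethylsilyloxy)ethyl]-5-hydroxypentanoate | C/C(=C\CC/C(=C/I)CO[C@@](CCO[Si](C)(C)C(C)(C)C)(CCCO)C(=O)OCC[Si](C)(C)C)CO[Si](c1ccccc1)(c1ccccc1)C(C)(C)C | intermediate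
22 | (R)-4-{[(2Z,5E)-7-(tert-butyldiphenylsilyloxy)-2-(iodomethylidene)-6-methylhept-5-en-1-yl]oxy}-4-[2-(tert-butyldimethylsilyloxy)ethyl]-5-oxo-5-[2-(trimethylsilyl)ethoxy]pentanoic acid | C/C(=C\CC/C(=C/I)CO[C@@](CCO[Si](C)(C)C(C)(C)C)(CCC(=O)O)C(=O)OCC[Si](C)(C)C)CO[Si](c1ccccc1)(c1ccccc1)C(C)(C)C | intermediate
23 | N-hydroxyphthalimide | O=C1N(O)C(=O)c2ccccc12 | starting material
24 | 1,3-dioxoisoindolin-2-yl ester of 22 (R) | C/C(=C\CC/C(=C/I)CO[C@@](CCO[Si](C)(C)C(C)(C)C)(CCC(=O)ON1C(=O)c2ccccc2C1=O)C(=O)OCC[Si](C)(C)C)CO[Si](c1ccccc1)(c1ccccc1)C(C)(C)C | intermediate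
25 | 2-(trimethylsilyl)ethyl (R)-2-[2-(tert-butyldimethylsilyloxy)ethyl]-6-[(E)-5-(tert-butyldiphenylsilyloxy)-4-methylpent-3-en-1-yl]-2,3,4,7-tetrahydrooxepine-2-carboxylate | C/C(=C\CCC1=CCC[C@@](CCO[Si](C)(C)C(C)(C)C)(C(=O)OCC[Si](C)(C)C)OC1)CO[Si](c1ccccc1)(c1ccccc1)C(C)(C)C | intermediate
26 | 2-(trimethylsilyl)ethyl (R)-6-[(E)-5-(tert-butyldiphenylsilyloxy)-4-methylpent-3-en-1-yl]-2-(2-hydroxyethyl)-2,3,4,7-tetrahydrooxepine-2-carboxylate | C/C(=C\CCC1=CCC[C@@](CCO)(C(=O)OCC[Si](C)(C)C)OC1)CO[Si](c1ccccc1)(c1ccccc1)C(C)(C)C | intermediate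
27 | 2-(trimethylsilyl)ethyl (R)-6-[(E)-5-(tert-butyldiphenylsilyloxy)-4-methylpent-3-en-1-yl]-2-(2-oxoethyl)-2,3,4,7-tetrahydrooxepine-2-carboxylate | C/C(=C\CCC1=CCC[C@@](CC=O)(C(=O)OCC[Si](C)(C)C)OC1)CO[Si](c1ccccc1)(c1ccccc1)C(C)(C)C | intermediate
28 | hydroquinone | Oc1ccc(O)cc1 | starting material
29 | 1,4-bis(methoxymethoxy)benzene | COCOc1ccc(OCOC)cc1 | intermediate
30 | [2,5-bis(methoxymethoxy)phenyl]lithium | [Li]c1cc(OCOC)ccc1OCOC | intermediate
31 | 2-(trimethylsilyl)ethyl (R)-2-{2-[2,5-bis(methoxymethoxy)phenyl]-2-hydroxyethyl}-6-[(E)-5-(tert-butyldiphenylsilyloxy)-4-methylpent-3-en-1-yl]-2,3,4,7-tetrahydrooxepine-2-carboxylate (carbinol epimers) | C/C(=C\CCC1=CCC[C@@](CC(O)c2cc(OCOC)ccc2OCOC)(C(=O)OCC[Si](C)(C)C)OC1)CO[Si](c1ccccc1)(c1ccccc1)C(C)(C)C | intermediate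
32 | 2-(trimethylsilyl)ethyl (R)-2-{2-[2,5-bis(methoxymethoxy)phenyl]-2-oxoethyl}-6-[(E)-5-(tert-butyldiphenylsilyloxy)-4-methylpent-3-en-1-yl]-2,3,4,7-tetrahydrooxepine-2-carboxylate | C/C(=C\CCC1=CCC[C@@](CC(=O)c2cc(OCOC)ccc2OCOC)(C(=O)OCC[Si](C)(C)C)OC1)CO[Si](c1ccccc1)(c1ccccc1)C(C)(C)C | intermediate
33 | 2-(trimethylsilyl)ethyl (R)-2-{2-[2,5-bis(methoxymethoxy)phenyl]-2-oxoethyl}-6-[(E)-5-hydroxy-4-methylpent-3-en-1-yl]-2,3,4,7-tetrahydrooxepine-2-carboxylate | C/C(=C\CCC1=CCC[C@@](CC(=O)c2cc(OCOC)ccc2OCOC)(C(=O)OCC[Si](C)(C)C)OC1)CO | intermediate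
34 | p-coumaric acid | OC(=O)/C=C/c1ccc(O)cc1 | starting material
35 | tert-butyldimethylsilyl (E)-3-[4-(tert-butyldimethylsilyloxy)phenyl]prop-2-enoate | CC(C)(C)[Si](C)(C)OC(=O)/C=C/c1ccc(O[Si](C)(C)C(C)(C)C)cc1 | intermediate
36 | (E)-3-[4-(tert-butyldimethylsilyloxy)phenyl]prop-2-enoic acid | OC(=O)/C=C/c1ccc(O[Si](C)(C)C(C)(C)C)cc1 | intermediate
37 | 2-(trimethylsilyl)ethyl (R)-2-{2-[2,5-bis(methoxymethoxy)phenyl]-2-oxoethyl}-6-[(E)-5-({(E)-3-[4-(tert-butyldimethylsilyloxy)phenyl]prop-2-enoyl}oxy)-4-methylpent-3-en-1-yl]-2,3,4,7-tetrahydrooxepine-2-carboxylate | C/C(=C\CCC1=CCC[C@@](CC(=O)c2cc(OCOC)ccc2OCOC)(C(=O)OCC[Si](C)(C)C)OC1)COC(=O)/C=C/c1ccc(O[Si](C)(C)C(C)(C)C)cc1 | intermediate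
38 | (R)-2-{2-[2,5-bis(methoxymethoxy)phenyl]-2-oxoethyl}-6-[(E)-5-{[(E)-3-(4-hydroxyphenyl)prop-2-enoyl]oxy}-4-methylpent-3-en-1-yl]-2,3,4,7-tetrahydrooxepine-2-carboxylic acid | C/C(=C\CCC1=CCC[C@@](CC(=O)c2cc(OCOC)ccc2OCOC)(C(=O)O)OC1)COC(=O)/C=C/c1ccc(O)cc1 | intermediate
39 | (R)-2-[2-(2,5-dihydroxyphenyl)-2-oxoethyl]-6-[(E)-5-{[(E)-3-(4-hydroxyphenyl)prop-2-enoyl]oxy}-4-methylpent-3-en-1-yl]-2,3,4,7-tetrahydrooxepine-2-carboxylic acid (CNP0602535.1) | C/C(=C\CCC1=CCC[C@@](CC(=O)c2cc(O)ccc2O)(C(=O)O)OC1)COC(=O)/C=C/c1ccc(O)cc1 | target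

**Step count and risks**

Total: 24 steps. Longest linear sequence: 18 steps (steps 1–5, 10–16, 18–20, 22–24, from (R)-malic acid).

The three steps most likely to fail:

Step 14 (proposed new method). The C4 radical may be reduced, dimerise or take the allylic, oxygen-bearing hydrogen from C7 before nickel captures it, or the two ends of different molecules may couple and give oligomers. The fallback forms the same C4–C5 bond by known chemistry and sets out from acid 22. Oxidative decarboxylation of 22 (Kochi reaction: Pb(OAc)4, Cu(OAc)2 cat., pyridine, benzene, 80 °C) should turn the CH2CH2CO2H arm into a vinyl group and give 2-(trimethylsilyl)ethyl (S)-2-{[(2Z,5E)-7-(tert-butyldiphenylsilyloxy)-2-(iodomethylidene)-6-methylhept-5-en-1-yl]oxy}-2-[2-(tert-butyldimethylsilyloxy)ethyl]but-3-enoate F1 (same spatial arrangement; the descriptor changes because vinyl outranks the arm). 9-BBN in THF should add to the vinyl group only, placing boron on the terminal carbon (the future C4), to give the B-alkyl-9-BBN adduct of F1 F2. Without isolation, an intramolecular B-alkyl Suzuki–Miyaura coupling with the Z-alkenyl iodide (Pd(dppf)Cl2, AsPh3, Cs2CO3, DMF–THF–H2O, high dilution, rt → 50 °C) closes the ring and comes back to the route at 25.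

Step 10. The hindered tertiary alkoxide may alkylate slowly, and while it waits the silyl group of the arm may shift to the tertiary oxygen, after which the freed primary alkoxide can close a lactone onto the ester. The fallback avoids the alkoxide altogether and sets out from alcohol 17. Treatment with Cl3CCN and DBU (cat.) in CH2Cl2 at 0 °C should give (2Z,5E)-7-(tert-butyldiphenylsilyloxy)-2-(iodomethylidene)-6-methylhept-5-en-1-yl 2,2,2-trichloroacetimidate F3. Acid-catalysed alkylation of the neutral tertiary alcohol 10 with F3 (TMSOTf cat., CH2Cl2–cyclohexane, −20 °C) comes back to the route at 19.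

Step 18. The lithium alkoxide formed in the addition may close onto the neighbouring ester (five-membered lactone), and the aryllithium may act as a base on the aldehyde and open the oxepine by β-elimination of the ring oxygen. The fallback makes the aryl ketone under neutral, palladium-catalysed conditions and sets out from aldehyde 27. Pinnick oxidation (NaClO2, NaH2PO4, 2-methylbut-2-ene, t-BuOH–H2O) should give 2-[(R)-6-[(E)-5-(tert-butyldiphenylsilyloxy)-4-methylpent-3-en-1-yl]-2-{[2-(trimethylsilyl)ethoxy]carbonyl}-2,3,4,7-tetrahydrooxepin-2-yl]acetic acid F4. Condensation with ethanethiol (DIC, DMAP cat., CH2Cl2) gives the S-ethyl thioester of F4 F5. Aryllithium 30 is quenched with B(OMe)3 and worked up with mild aqueous acid to give [2,5-bis(methoxymethoxy)phenyl]boronic acid F6. Liebeskind–Srogl coupling of F5 with F6 (Pd2(dba)3, tri(2-furyl)phosphine, copper thiophene-2-carboxylate CuO2CC4H3S, THF, 50 °C) gives the ketone directly and comes back to the route at 32, so step 19 is not needed.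

**Further compounds**
F1 | step 14 | 2-(trimethylsilyl)ethyl (S)-2-{[(2Z,5E)-7-(tert-butyldiphenylsilyloxy)-2-(iodomethylidene)-6-methylhept-5-en-1-yl]oxy}-2-[2-(tert-butyldimethylsilyloxy)ethyl]but-3-enoate | C/C(=C\CC/C(=C/I)CO[C@@](CCO[Si](C)(C)C(C)(C)C)(C=C)C(=O)OCC[Si](C)(C)C)CO[Si](c1ccccc1)(c1ccccc1)C(C)(C)C
F2 | step 14 | B-alkyl-9-BBN adduct of F1 (2-(9-borabicyclo[3.3.1]nonan-9-yl)ethyl group on C2; R) | C/C(=C\CC/C(=C/I)CO[C@@](CCO[Si](C)(C)C(C)(C)C)(CCB1C2CCCC1CCC2)C(=O)OCC[Si](C)(C)C)CO[Si](c1ccccc1)(c1ccccc1)C(C)(C)C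
F3 | step 10 | (2Z,5E)-7-(tert-butyldiphenylsilyloxy)-2-(iodomethylidene)-6-methylhept-5-en-1-yl 2,2,2-trichloroacetimidate | C/C(=C\CC/C(=C/I)COC(=N)C(Cl)(Cl)Cl)CO[Si](c1ccccc1)(c1ccccc1)C(C)(C)C
F4 | step 18 | 2-[(R)-6-[(E)-5-(tert-butyldiphenylsilyloxy)-4-methylpent-3-en-1-yl]-2-{[2-(trimethylsilyl)ethoxy]carbonyl}-2,3,4,7-tetrahydrooxepin-2-yl]acetic acid | C/C(=C\CCC1=CCC[C@@](CC(=O)O)(C(=O)OCC[Si](C)(C)C)OC1)CO[Si](c1ccccc1)(c1ccccc1)C(C)(C)C
F5 | step 18 | S-ethyl thioester of F4 | C/C(=C\CCC1=CCC[C@@](CC(=O)SCC)(C(=O)OCC[Si](C)(C)C)OC1)CO[Si](c1ccccc1)(c1ccccc1)C(C)(C)C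
F6 | step 18 | [2,5-bis(methoxymethoxy)phenyl]boronic acid | OB(O)c1cc(OCOC)ccc1OCOC
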